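Remark on the chemistry: every intermediate carries the germacrane locants of the target (C1–C15); in the cyclohexane series C1 bears the isopropenyl group (C10 with C9 and C14), C4 bears C15, and C5 and C6 are the oxygenated carbons. The target is taken as the single isomer 1R,5S,6R,7R,8R,10R encoded by its SMILES. The descriptors of 16 (1S,3S,5S,6S), 19 (3S,5S,8R) and 36 were checked against one another and are consistent, so no structure needed correction.

## Structural features

The target is a germacranolide: a ten-membered carbocycle (C1–C10) trans-fused across C7–C8 to an α-methylene-γ-butyrolactone (C11, C12, C13, ring oxygen on C8). The large ring carries a trans 1,10-epoxide (C10 bears the methyl C14), a C3 ketone cross-conjugated with the exocyclic C4=C15 methylene, a (Z)-2-methylbut-2-enoate (angelate) on O5 and a free hydroxyl on C6. Four contiguous stereocentres C5–C8 lie on one flank, with O5, O6 and O8 on one face and C11 on the other; the epoxide carbons C1 and C10 are remote from them. Several groups are fragile. The methylene lactone and the exo-methylene enone are Michael acceptors, the ketone is β,γ to the epoxide so that base opens it, the Z ester can isomerise or migrate to O6, O6 can translactonise onto C12, and acid can trigger transannular reactions. The real difficulty is to make a ten-membered ring with defined configuration at C5–C8 on a flexible ring, and to order the late steps so that each fragile group appears only after the reagents that would destroy it. The key step exploits the fact that C1–C6 with C15 and the C9/C10/C14 branch on C1 are the skeleton of carvone. A vinyl group on C6 (C7, C8) and the isopropenyl group form a 3-oxido-1,5-diene, C8=C7–C6(O)–C1–C10=C9, whose [3,3] shift joins C8 to C9 and breaks C1–C6. The six-membered ring is thereby enlarged by C7–C10 to the ten-membered ring, leaving an enolate at C6/C7 for the lactone side chain and the E C1=C10 alkene for the epoxide.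

## Logic of the disconnections

36 to 35 and 34: the C3 carbonyl is taken back to the allylic alcohol, and O3 and O6 to silyl ethers. No skeletal bond is cut. The exo-methylene enone and the β,γ-epoxy ketone are the most sensitive parts, so they are made last under neutral conditions. The forward steps must spare the epoxide during desilylation and oxidise only the allylic hydroxyl.

34 to 33: the C1–O and C10–O bonds are cut back to the E C1=C10 alkene. The alkene is inert to every earlier base, hydride and Lewis acid and is the most electron-rich of the five alkenes. This removes two stereocentres, but the forward step needs face selectivity from the ring conformation.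

33 to 30 and 31: the O5–acyl bond is cut. The Z ester would not survive enolate chemistry, so it enters after the lactone is complete. The forward acylation must not isomerise the ester and must find O5 as the only free hydroxyl.

30 to 28 to 25: the O5 acetal is restored and the C11=C13 bond is cut back to a lactone methylene. The Michael acceptor is thereby absent during hydride and enolate steps on the ring. The forward methylenation requires the lactone α-carbon to be the only enolisable site, so C6 must be a silyl ether and not a ketone.

25 to 24 to 23: the O6–Si bond and then the C6–H bond are cut back to the C6 ketone. The ketone is the direct outcome of the ring expansion, and the neighbouring O5 acetal offers chelation control. The forward reduction must deliver hydride to one face.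

23 to 21: the C12–O8 lactone bond is cut and O8 returns to its 4-methoxybenzyl ether. This separates the lactone closure from the C–C bond formation. The forward step needs an ether cleavage that leaves the silyl ether, acetal and alkenes alone.

21 to 19: the C7–C11 bond is cut. The silyl enol ether places nucleophilic character exactly at C7, and the two lactone carbons come from a commercial haloacetate. The forward alkylation must occur on one face of the enolate without β-elimination of O8.

19 to 16: C8–C9 is cut and C1–C6 is re-formed (retro [3,3]). The ten-membered ring, the E alkene and C8 are thereby traced to a cyclohexanol in which stereocontrol is simple. The forward step needs the vinyl and isopropenyl groups trans, a Z enol ether and a regiospecific trap of the enolate.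

16 to 10 and 14: the C6–C7 bond is cut to a ketone and a (Z)-alkoxyvinyl metal. The forward addition must come from the face opposite the isopropenyl group.

14 to 12 to 11: the C–Br bond and the vinyl–oxygen bond are cut back to the benzylic alcohol. The forward elimination must favour the Z bromide.

10 to 9 to 8 to 7: the C6 carbonyl is taken back to a silyl-protected alcohol and the O3 silyl ether to the free alcohol. The three oxygens are thereby differentiated one at a time, and the forward steps need selective cleavage of the triethylsilyl ether.

7 to 6 to 5 to 4: the C4=C15 alkene and C3–OH are taken back to the 3,4-epoxide, the acetal to the free C5 alcohol, and the epoxide to the C3=C4 alkene. O3 is thus derived from O5 by a directed epoxidation. The forward isomerisation must remove a proton from C15 and not from C2.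

4 to 3 to 1: the C5–H bond is cut back to the enone carbonyl and the C6–O bond to the α′-position of the enone. Every ring stereocentre is thereby referred to the single stereocentre of 1. The forward reduction must place O5 cis to the isopropenyl group.

## Other disconnections considered

Alternative 1: The cut goes through C3–C4 and O–C5 of a 4-methylene-isoxazoline that stands for the C3 ketone, the C4 methylene and the C5 oxygen. In the forward sense the primary nitro group at C3 of the open-chain lactone A2 is dehydrated (PhNCO, Et3N) to the dipole, which adds across C4=C5 of the terminal allene and closes the ten-membered ring and the heterocycle together to give A1.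
- In its favour: the whole C3–C5 triad appears in its final oxidation pattern, since reductive N–O cleavage and hydrolysis would unveil the ketone and the C5 hydroxyl without protecting groups at C3 or C5. The lactone and C6–C8 are already in place, with the methylene masked as the amine.
- Against it here: the ring is closed end to end, so dilution is needed and dimerisation of the dipole competes. The dipole must choose the inner allene bond, the right orientation and the right face at C5, guided only by the C6 silyloxy stereocentre. A2 needs its own acyclic synthesis of the C6–C8 triad.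
- Comparison: both plans form the macrocycle and one oxygenated stereocentre in one pericyclic step. The chosen plan does so from a cyclohexane chair, with no entropic penalty and with the configuration fixed by alkene geometry. Alternative 1 is the better plan in functional-group economy at C3–C5 (no silyl ether, no acetal, no late oxidation). In step count the two are probably about equal once A2 is included. In predictability of the ring-forming stereochemistry the chosen plan is stronger.

Alternative 2: The cut removes C12 as carbon monoxide, through C11–C12 and C12–O8. In the forward sense the homopropargylic alcohol A4 (C7 ethynyl trans to the C8 hydroxyl on the finished ten-membered ring) is treated with PdCl2(PPh3)2, SnCl2 and CO. An alkoxycarbonyl–palladium species at O8 adds syn across the alkyne and protonolysis releases the methylene lactone A3.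
- In its favour: carbonyl, ring and exocyclic methylene arise in one step without any enolate, so the angelate and both silyl ethers can already be present and the late exchange at O5 disappears. No stereocentre is created, so the step has no stereochemical risk.
- Against it here: it does not make the macrocycle, so the ring and the C5–C8 tetrad must come from elsewhere, including a C7 ethynyl group trans to O8, which is harder to install than an acetate side chain on an enolate. SnCl2 and palladium hydride species may attack the allylic silyl ether or the 1(10),4(15)-diene.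
- Comparison: for the lactone itself Alternative 2 is better in step count (one step against alkylation, lactonisation and methylenation) and equal in stereochemical demand. As an overall plan it leaves open what the chosen plan solves, namely the origin of the ring and of C8. The two are not exclusive.

Alternative 3: The cut is C5=C6, with O5 and O6 taken back to a Z alkene. In the forward sense second-generation Grubbs catalyst joins the C6 vinyl group of lactone A6 to the terminal alkene of the 2-substituted butadiene at C4, releasing the C2 fragment, to give the (5Z)-diene A5. OsO4 would then add O5 and O6 syn.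
- In its favour: the plan is convergent. Epoxide, lactone and C3 are made on small fragments where reagent control is available, which is better than the late substrate-controlled epoxidation of the chosen plan. O5 and O6 arise together with the right relative configuration.
- Against it here: a ten-membered ring is closed end to end, with competition from the methylene lactone, from the internal diene bond and from oligomerisation. Z geometry rests on ring strain alone. Afterwards OsO4 must pick one alkene of four and one face, and only O5 may be acylated.
- Comparison: Alternative 3 is equal or better in convergence and in the length of the longest linear sequence, and better for the epoxide. It is weaker in the ring-forming event (a catalyst-mediated equilibrium against a stereospecific unimolecular ring expansion) and in telling O5 from O6, which the chosen plan settles by introducing them at different oxidation levels.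

Key step: step 12

## Route

Step 1
Reactants: 1 (R)-carvone
Product: 3 trans-6-(triethylsilyloxy)carvone [(5S,6S)-2-methyl-5-(prop-1-en-2-yl)-6-(triethylsilyloxy)cyclohex-2-en-1-one], via triethylsilyl dienol ether 2 (not isolated)
Conditions: LiN(i-Pr)2, THF, −78 °C; Et3SiCl, −78 → 0 °C; then mCPBA, CH2Cl2, −20 °C
Reagents that add atoms: chlorotriethylsilane CC[Si](Cl)(CC)CC; mCPBA OOC(=O)c1cccc(Cl)c1
Why: Kinetic deprotonation at C6 gives the cross-conjugated dienolate, which is silylated on oxygen; Rubottom oxidation then epoxidises the electron-rich C5=C6 enol ether anti to the neighbouring isopropenyl group and the silyl group migrates to the new oxygen. The C6 configuration is temporary, because C6 becomes a ketone in step 8.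

Step 2
Reactants: 3 trans-6-(triethylsilyloxy)carvone
Product: 4 cyclohexenol with C5–OH cis to the C1 isopropenyl group and trans to C6–OSiEt3
Conditions: NaBH4, CeCl3·7H2O, MeOH, −78 °C
Reagents that add atoms: none
Why: Luche reduction is 1,2-selective, and axial hydride delivery to the half-chair with both ring substituents equatorial should give the equatorial alcohol cis to isopropenyl. This sets C5 (S), the only carvone-controlled stereocentre that reaches the target unchanged.

Step 3
Reactants: 4 cyclohexenol
Product: 5 3,4-epoxy alcohol with the epoxide oxygen cis to C5–OH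
Conditions: VO(acac)2 (cat.), t-BuOOH, CH2Cl2, 0 → 25 °C
Reagents that add atoms: tert-butyl hydroperoxide CC(C)(C)OO
Why: In this hydroxyl-directed epoxidation the vanadium-bound peroxide is delivered from O5 to the syn face of C3=C4, and the unactivated isopropenyl group is left alone.

Step 4
Reactants: 5 epoxy alcohol
Product: 6 C5 methoxymethyl ether of 5
Conditions: MeOCH2Cl, i-Pr2NEt, CH2Cl2, 0 → 40 °C
Reagents that add atoms: chloromethyl methyl ether COCCl
Why: Acetal formation under amine buffering avoids an alkoxide next to the silyl ether. An acetal is chosen for O5 because a silyl group there would migrate to the cis C6 alkoxide in step 12.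

Step 5
Reactants: 6 epoxy acetal
Product: 7 allylic alcohol with C3–OH cis to C5–OCH2OMe and an exocyclic C4=C15 methylene
Conditions: Et2AlCl, lithium 2,2,6,6-tetramethylpiperidide, toluene, 0 °C
Reagents that add atoms: none
Why: In this aluminium amide epoxide-to-allylic-alcohol isomerisation, aluminium activates the epoxide oxygen and the amide removes a C15 proton in a syn elimination with cleavage of the tertiary C4–O bond. The C3–O bond is not touched, so O3 stays cis to O5.

Step 6
Reactants: 7 allylic alcohol
Product: 8 C3 tert-butyldimethylsilyl ether of 7
Conditions: t-BuMe2SiCl, imidazole, DMF, 25 °C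
Reagents that add atoms: tert-butyldimethylsilyl chloride CC(C)(C)[Si](C)(C)Cl
Why: This is a standard silylation of the only free hydroxyl.

Step 7
Reactants: 8 tris-protected triol
Product: 9 C6 alcohol (C3–OSiMe2t-Bu and C5–OCH2OMe retained)
Conditions: PPTS (cat.), MeOH/CH2Cl2, 0 °C
Reagents that add atoms: none
Why: Acid-catalysed methanolysis cleaves the triethylsilyl ether much faster than the tert-butyldimethylsilyl ether and does not touch the acetal.

Step 8
Reactants: 9 C6 alcohol
Product: 10 cyclohexanone (C6 carbonyl; C1 isopropenyl, C3 silyl ether and C5 acetal mutually cis; C4 methylene)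
Conditions: Dess–Martin periodinane, pyridine, CH2Cl2, 0 → 25 °C
Reagents that add atoms: none
Why: Dess–Martin oxidation under buffered, non-enolising conditions should keep the β,γ-unsaturated ketone (C1–H is α to the carbonyl and allylic) from epimerising or moving into conjugation.

Step 9
Reactants: 11 4-methoxybenzyl alcohol
Product: 12 4-methoxybenzyl vinyl ether
Conditions: Pd(OAc)2 (cat.), 1,10-phenanthroline (cat.), ethyl vinyl ether (solvent), 25 °C
Reagents that add atoms: ethyl vinyl ether C=COCC
Why: This is a palladium-catalysed transfer vinylation (transetherification) of a benzylic alcohol, driven by the excess of vinyl ether.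

Step 10
Reactants: 12 4-methoxybenzyl vinyl ether
Product: 14 (Z)-1-bromo-2-(4-methoxybenzyloxy)ethene, via 1,2-dibromoethyl ether 13 (not isolated)
Conditions: Br2, CH2Cl2, −78 °C; then i-Pr2NEt, −78 → 40 °C
Reagents that add atoms: bromine BrBr
Why: Bromine adds to the enol ether, and amine-induced loss of HBr from the α-bromo ether gives the β-bromo enol ether, for which the cis isomer is the favoured one. Residual E isomer is harmless, because its lithio derivative eliminates alkoxide by an anti pathway.

Step 11
Reactants: 10 cyclohexanone; 14 (Z)-1-bromo-2-(4-methoxybenzyloxy)ethene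
Product: 16 trans-1-[(Z)-2-(4-methoxybenzyloxy)vinyl]-2-isopropenylcyclohexanol (1S,3S,5S,6S; C6–OH cis to isopropenyl), via (Z)-vinyllithium 15 (not isolated)
Conditions: 14, t-BuLi (2 equiv), Et2O, −78 °C; then 10, THF, −78 °C
Reagents that add atoms: none
Why: Bromine–lithium exchange proceeds with retention and gives the Z reagent, which is stabilised by internal O–Li coordination. It should add to C6 by equatorial attack, anti to the two equatorial α-substituents (isopropenyl on C1, acetal on C5), so the vinyl group ends trans to isopropenyl with the hydroxyl axial.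

Step 12
Reactants: 16 dialkenyl cyclohexanol
Product: 19 ten-membered C6 trimethylsilyl enol ether (3S,5S,8R; C6=C7 with O6 cis to C8; E C1=C10; C8 4-methoxybenzyl ether), via potassium alkoxide 17 (not isolated), via potassium enolate 18 (not isolated)
Conditions: KH, 18-crown-6 (0.5 equiv), THF, 0 → 25 °C; then Me3SiCl, Et3N, −78 °C
Reagents that add atoms: chlorotrimethylsilane C[Si](C)(C)Cl
Why: Deprotonation gives alkoxide 17, whose C6–O⁻ bond weakens the adjacent C1–C6 bond, so the 3-oxido-1,5-diene C8=C7–C6–C1–C10=C9 undergoes the [3,3] shift (anionic oxy-Cope rearrangement) far below the temperature of the neutral reaction; the closest known reaction type is the ring expansion of trans-1,2-dialkenylcyclohexanol alkoxides to (E)-cyclodec-5-enone enolates. The ten-membered ring is not closed end to end but arises by ring enlargement, C8–C9 forming inside a six-centre chair array while the C1–C6 bond of the cyclohexane breaks. In the chair cyclohexane the vinyl and isopropenyl groups are both equatorial and gauche, which fits the chair array only; there C2 and C5 are equatorial, so C1=C10 is formed E and the enolate has O6 cis to C8. The new stereocentre C8 is controlled by the Z geometry of the enol ether: the Z oxygen is axial on C8, syn to the axial O6 where a potassium ion not held by the crown ether can span both oxygens, and this topography gives 8R. The step needs chair over boat selectivity and periselectivity over the second 3-oxido-1,5-diene C8=C7–C6–C5–C4=C15; the equatorial vinyl group is antiperiplanar to C4, so that array cannot reach a cyclic transition state. The enolate must also survive: the ring holds C9 perpendicular to the enolate plane, so the C8–O bond lies near the nodal plane and β-elimination is disfavoured, and Me3SiCl at −78 °C traps the enolate on oxygen before proton transfer towards C5 can occur.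

Step 13
Reactants: 19 trimethylsilyl enol ether
Product: 21 ethyl ester of the C7-alkylated ketone (C6 carbonyl; C7–CH2CO2Et trans to O8), via lithium enolate 20 (not isolated)
Conditions: MeLi, THF, 0 °C; then DMPU, ICH2CO2Et, −78 → −30 °C
Reagents that add atoms: ethyl iodoacetate CCOC(=O)CI
Why: Cleavage of the silyl enol ether by MeLi regenerates the C6–C7 enolate regiospecifically, and C-alkylation by the iodoacetate follows. With lithium solvated by DMPU the enolate should adopt the allylic-strain-minimised arrangement (H8 in the enolate plane, C9 over one face), so the electrophile enters anti to C9 on the ring periphery, trans to O8. An ethyl ester is used so that the lactone can close in step 14 without strong acid.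

Step 14
Reactants: 21 alkylated ketone
Product: 23 trans-fused keto lactone (8,12-olide with C6 carbonyl), via hydroxy ester 22 (not isolated)
Conditions: DDQ, CH2Cl2/pH 7 buffer, 0 °C; then PPTS (cat.), CH2Cl2, 25 °C
Reagents that add atoms: none
Why: Oxidative cleavage of the 4-methoxybenzyl ether frees O8, which closes the γ-lactone on the ester by acyl substitution. C11 and O8 are trans, so the ring fusion is trans, and no stereocentre is touched.

Step 15
Reactants: 23 keto lactone
Product: 24 C6 alcohol (6R; O6 on the face of O5 and O8)
Conditions: Zn(BH4)2, Et2O, −20 °C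
Reagents that add atoms: none
Why: In this chelation-controlled reduction zinc bridges the C6 carbonyl and the C5 acetal oxygen, and hydride enters from the side of C5–H, which should give the 5,6-anti (ring-cis) diol relationship. The lactone is inert to this reagent at low temperature.

Step 16
Reactants: 24 C6 alcohol
Product: 25 C6 tert-butyldimethylsilyl ether
Conditions: t-BuMe2SiOSO2CF3, 2,6-lutidine, CH2Cl2, −78 → 0 °C
Reagents that add atoms: tert-butyldimethylsilyl trifluoromethanesulfonate CC(C)(C)[Si](C)(C)OS(=O)(=O)C(F)(F)F
Why: Silylation without alkoxide formation avoids translactonisation of O6 onto C12 and removes the only acidic O–H before the enolate step.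

Step 17
Reactants: 25 bis-silyl lactone
Product: 28 α-methylene lactone (C11=C13), via Mannich base 26 (not isolated), via ammonium iodide 27 (not isolated)
Conditions: LiN(SiMe3)2, THF, −78 °C; CH2=NMe2+ I−, −78 → 0 °C; MeI, CH2Cl2, 25 °C; aq. NaHCO3
Reagents that add atoms: N,N-dimethylmethyleneiminium iodide C=[N+](C)C.[I-]
Why: The lactone enolate, the only enolisable site left, is aminomethylated at C11 (Mannich reaction with a preformed iminium salt). Quaternisation and mild-base elimination then give the exocyclic alkene.

Step 18
Reactants: 28 α-methylene lactone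
Product: 30 C5 alcohol, via bromomethyl ether 29 (not isolated)
Conditions: Me2BBr, CH2Cl2, −78 °C; then aq. NaHCO3, THF, 0 °C
Reagents that add atoms: none
Why: The bromoborane exchanges the methoxy group of the acetal at low temperature and the bromomethyl ether is hydrolysed on work-up. Silyl ethers, lactone and alkenes are not attacked under these aprotic conditions, and the C5–O bond is never broken.

Step 19
Reactants: 30 C5 alcohol; 31 angelic acid
Product: 33 C5 angelate, via mixed anhydride 32 (not isolated)
Conditions: 2,4,6-trichlorobenzoyl chloride, Et3N, toluene, 25 °C; then 30, 80 °C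
Reagents that add atoms: none
Why: In this Yamaguchi esterification the alcohol attacks the less hindered angeloyl carbonyl of the mixed anhydride. Without a nucleophilic catalyst or strong base the Z geometry should be kept.

Step 20
Reactants: 33 C5 angelate
Product: 34 1,10-epoxide (1R,10R)
Conditions: mCPBA, Na2HPO4, CH2Cl2, −20 → 0 °C
Reagents that add atoms: mCPBA OOC(=O)c1cccc(Cl)c1
Why: In this Prilezhaev epoxidation the trisubstituted C1=C10 bond is the most electron-rich of the five alkenes (C4=C15 is flanked by two oxygenated carbons and the other three are conjugated to carbonyls). Syn addition to the E alkene gives the trans epoxide, and attack on the exposed outer face of the ring is expected to give 1R,10R.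

Step 21
Reactants: 34 epoxide
Product: 35 3,6-diol
Conditions: HF·pyridine, pyridine, THF, 0 → 25 °C
Reagents that add atoms: none
Why: Buffered fluoride removes both silyl ethers without forming alkoxides, so acyl migration, translactonisation and epoxide opening are avoided.

Step 22
Reactants: 35 3,6-diol
Product: 36 target germacranolide (1R,5S,6R,7R,8R,10R)
Conditions: MnO2, CH2Cl2, 25 °C
Reagents that add atoms: none
Why: MnO2 oxidises only the allylic C3 alcohol; the C6 alcohol is not allylic. The neutral heterogeneous conditions tolerate the β,γ-epoxy ketone, the angelate and the lactone.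

## Compound list

1 | (R)-carvone | CC1=CC[C@H](CC1=O)C(C)=C | starting material
2 | triethylsilyl dienol ether of 1 (C5–OSiEt3; C5=C6 and C3=C4) | CC[Si](CC)(CC)OC1=C[C@H](C(C)=C)CC=C1C | intermediate
3 | (5S,6S)-2-methyl-5-(prop-1-en-2-yl)-6-(triethylsilyloxy)cyclohex-2-en-1-one (C6–OSiEt3 trans to isopropenyl) | CC[Si](CC)(CC)O[C@H]1[C@H](C(C)=C)CC=C(C)C1=O | intermediate
4 | cyclohexenol: C5–OH cis to isopropenyl, trans to C6–OSiEt3 | CC[Si](CC)(CC)O[C@H]1[C@H](C(C)=C)CC=C(C)[C@@H]1O | intermediate
5 | 3,4-epoxide of 4, epoxide oxygen cis to C5–OH | CC[Si](CC)(CC)O[C@H]1[C@H](C(C)=C)C[C@@H]2O[C@]2(C)[C@@H]1O | intermediate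
6 | C5 methoxymethyl ether of 5 | CC[Si](CC)(CC)O[C@H]1[C@H](C(C)=C)C[C@@H]2O[C@]2(C)[C@@H]1OCOC | intermediate
7 | allylic alcohol: C3–OH cis to C5–OCH2OMe, C4=C15 methylene, C6–OSiEt3 | CC[Si](CC)(CC)O[C@H]1[C@H](C(C)=C)C[C@H](O)C(=C)[C@@H]1OCOC | intermediate
8 | C3 tert-butyldimethylsilyl ether of 7 | CC[Si](CC)(CC)O[C@H]1[C@H](C(C)=C)C[C@H](O[Si](C)(C)C(C)(C)C)C(=C)[C@@H]1OCOC | intermediate
9 | C6 alcohol (C3 silyl ether, C5 acetal) | O[C@H]1[C@H](C(C)=C)C[C@H](O[Si](C)(C)C(C)(C)C)C(=C)[C@@H]1OCOC | intermediate
10 | cyclohexanone: C6 carbonyl, C1 isopropenyl, C3 silyl ether, C4 methylene, C5 acetal (substituents all cis) | O=C1[C@H](C(C)=C)C[C@H](O[Si](C)(C)C(C)(C)C)C(=C)[C@@H]1OCOC | intermediate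
11 | 4-methoxybenzyl alcohol | COc1ccc(CO)cc1 | starting material
12 | 4-methoxybenzyl vinyl ether | C=COCc1ccc(OC)cc1 | intermediate
13 | 1,2-dibromoethyl 4-methoxybenzyl ether | BrCC(Br)OCc1ccc(OC)cc1 | intermediate
14 | (Z)-1-bromo-2-(4-methoxybenzyloxy)ethene | Br/C=C\OCc1ccc(OC)cc1 | intermediate
15 | (Z)-2-(4-methoxybenzyloxy)vinyllithium | [Li]/C=C\OCc1ccc(OC)cc1 | intermediate
16 | (1S,3S,5S,6S)-trans-1-[(Z)-2-(4-methoxybenzyloxy)vinyl]-2-isopropenylcyclohexanol with C3 silyl ether, C4 methylene, C5 acetal | O[C@]1(/C=C\OCc2ccc(OC)cc2)[C@H](C(C)=C)C[C@H](O[Si](C)(C)C(C)(C)C)C(=C)[C@@H]1OCOC | intermediate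
17 | potassium alkoxide of 16 | [K+].[O-][C@]1(/C=C\OCc2ccc(OC)cc2)[C@H](C(C)=C)C[C@H](O[Si](C)(C)C(C)(C)C)C(=C)[C@@H]1OCOC | intermediate
18 | ten-membered potassium enolate (C6–OK, C6=C7) | [K+].[O-]/C1=C\[C@H](OCc2ccc(OC)cc2)C/C(C)=C/C[C@H](O[Si](C)(C)C(C)(C)C)C(=C)[C@@H]1OCOC | intermediate
19 | (3S,5S,8R) ten-membered C6 trimethylsilyl enol ether, E C1=C10, C8 4-methoxybenzyl ether | C[Si](C)(C)O/C1=C\[C@H](OCc2ccc(OC)cc2)C/C(C)=C/C[C@H](O[Si](C)(C)C(C)(C)C)C(=C)[C@@H]1OCOC | intermediate
20 | lithium enolate corresponding to 19 | [Li+].[O-]/C1=C\[C@H](OCc2ccc(OC)cc2)C/C(C)=C/C[C@H](O[Si](C)(C)C(C)(C)C)C(=C)[C@@H]1OCOC | intermediate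
21 | C6 ketone with C7–CH2CO2Et trans to the C8 ether oxygen | O=C1[C@@H](CC(=O)OCC)[C@H](OCc2ccc(OC)cc2)C/C(C)=C/C[C@H](O[Si](C)(C)C(C)(C)C)C(=C)[C@@H]1OCOC | intermediate
22 | C8 hydroxy ester from 21 | O=C1[C@@H](CC(=O)OCC)[C@H](O)C/C(C)=C/C[C@H](O[Si](C)(C)C(C)(C)C)C(=C)[C@@H]1OCOC | intermediate
23 | trans-fused 8,12-olide with C6 ketone | C1C(=O)O[C@@H]2C/C(C)=C/C[C@H](O[Si](C)(C)C(C)(C)C)C(=C)[C@H](OCOC)C(=O)[C@@H]12 | intermediate
24 | 6R alcohol of 23 (O6 cis to O5 and O8) | C1C(=O)O[C@@H]2C/C(C)=C/C[C@H](O[Si](C)(C)C(C)(C)C)C(=C)[C@H](OCOC)[C@H](O)[C@@H]12 | intermediate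
25 | C6 tert-butyldimethylsilyl ether of 24 | C1C(=O)O[C@@H]2C/C(C)=C/C[C@H](O[Si](C)(C)C(C)(C)C)C(=C)[C@H](OCOC)[C@H](O[Si](C)(C)C(C)(C)C)[C@@H]12 | intermediate
26 | C11 dimethylaminomethyl lactone (C11 epimers) | CN(C)CC1C(=O)O[C@@H]2C/C(C)=C/C[C@H](O[Si](C)(C)C(C)(C)C)C(=C)[C@H](OCOC)[C@H](O[Si](C)(C)C(C)(C)C)[C@@H]12 | intermediate
27 | trimethylammonium iodide of 26 | C[N+](C)(C)CC1C(=O)O[C@@H]2C/C(C)=C/C[C@H](O[Si](C)(C)C(C)(C)C)C(=C)[C@H](OCOC)[C@H](O[Si](C)(C)C(C)(C)C)[C@@H]12.[I-] | intermediate
28 | α-methylene lactone with C3 and C6 silyl ethers and C5 acetal | C=C1C(=O)O[C@@H]2C/C(C)=C/C[C@H](O[Si](C)(C)C(C)(C)C)C(=C)[C@H](OCOC)[C@H](O[Si](C)(C)C(C)(C)C)[C@@H]12 | intermediate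
29 | C5 bromomethyl ether from 28 | C=C1C(=O)O[C@@H]2C/C(C)=C/C[C@H](O[Si](C)(C)C(C)(C)C)C(=C)[C@H](OCBr)[C@H](O[Si](C)(C)C(C)(C)C)[C@@H]12 | intermediate
30 | C5 alcohol | C=C1C(=O)O[C@@H]2C/C(C)=C/C[C@H](O[Si](C)(C)C(C)(C)C)C(=C)[C@H](O)[C@H](O[Si](C)(C)C(C)(C)C)[C@@H]12 | intermediate
31 | angelic acid | C/C=C(/C)C(=O)O | starting material
32 | angelic 2,4,6-trichlorobenzoic anhydride | C/C=C(/C)C(=O)OC(=O)c1c(Cl)cc(Cl)cc1Cl | intermediate
33 | C5 angelate with C3 and C6 silyl ethers, E C1=C10 | C=C1C(=O)O[C@@H]2C/C(C)=C/C[C@H](O[Si](C)(C)C(C)(C)C)C(=C)[C@H](OC(=O)/C(C)=C\C)[C@H](O[Si](C)(C)C(C)(C)C)[C@@H]12 | intermediate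
34 | (1R,10R)-1,10-epoxide of 33 | C=C1C(=O)O[C@@H]2C[C@@]3(C)O[C@@H]3C[C@H](O[Si](C)(C)C(C)(C)C)C(=C)[C@H](OC(=O)/C(C)=C\C)[C@H](O[Si](C)(C)C(C)(C)C)[C@@H]12 | intermediate
35 | epoxy 3,6-diol | C=C1C(=O)O[C@@H]2C[C@@]3(C)O[C@@H]3C[C@H](O)C(=C)[C@H](OC(=O)/C(C)=C\C)[C@H](O)[C@@H]12 | intermediate
36 | CNP0348992.5 (1R,5S,6R,7R,8R,10R) | C=C1C(=O)O[C@@H]2C[C@@]3(C)O[C@@H]3CC(=O)C(=C)[C@H](OC(=O)/C(C)=C\C)[C@H](O)[C@@H]12 | target

## Step count and least certain steps

Total: 22 steps. Longest linear sequence: 20 steps (steps 1–8 and 11–22, from 1).

**Step 12 (key step).** The rearrangement may leave the chair array, through a boat-like or a cleavage–recombination pathway, because the chair carries two syn-axial oxygens; this would erode control at C8 and the alkene geometry. The enolate may also lose the C8 alkoxy group by β-elimination before it is trapped. Fallback (oxygen at C8 introduced after the ring expansion), setting out from 10: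
- CH2=CHMgBr in THF at −78 °C gives the vinyl carbinol F1.
- KH/18-crown-6 and then Me3SiCl give the silyl enol ether F2, the best-precedented form of this ring expansion.
- Pd(OAc)2 in MeCN (Saegusa–Ito oxidation) gives the (E)-enone F3.
- Conjugate borylation with bis(pinacolato)diboron, CuCl, NaOt-Bu and a chiral bisphosphine in THF/MeOH, the ligand enantiomer chosen for the 8R face, gives the β-boryl ketone F4.
- NaBO3·4H2O gives the β-hydroxy ketone F5.
- 4-Methoxybenzyl trichloroacetimidate with La(OTf)3 (cat.) gives the ether F6.
- Kinetic deprotonation on the C7 side with LiN(i-Pr)2 and alkylation with ICH2CO2Et return to the route at 21.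

**Step 13.** The electrophile may enter on the other face of the enolate, through the lithium-chelated arrangement that holds O8 in the enolate plane. Proton exchange between enolate and product could also erode C5. Fallback (thermodynamic instead of kinetic control at C7), setting out from 19: the C7-epimeric ester F7 is carried through the DDQ cleavage and lactonisation to the cis-fused keto lactone F8. F8 is equilibrated with catalytic DBU in CH2Cl2 through the C6 enol and comes back to the route at 23. A ten-membered ring accommodates the large C6–C7–C8–C9 torsion of a trans-fused γ-lactone better than the small one of the cis isomer, and loss of the ring oxygen from the enolate is a disfavoured 5-endo type process.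

**Step 15.** Hydride delivery may show poor facial selectivity if the zinc chelate does not form or if the ring shields the chelate-controlled face. Fallback (inversion instead of selective reduction), setting out from 23: the 6-epimeric alcohol F9 is converted by Mitsunobu reaction (PPh3, diisopropyl azodicarboxylate, ClCH2CO2H) into the inverted chloroacetate F10. Cleavage with thiourea and NaHCO3 in EtOH comes back to the route at 24.

**Step 20.** The epoxidation may show poor facial selectivity, because the two faces of the E alkene belong to two interconverting ring conformers, and some attack at C4=C15 is possible. Fallback (epoxidation moved to the end, on a ring of different shape with only one nucleophilic alkene), setting out from 33: HF·pyridine gives the diene diol F11, and MnO2 gives the dienone F12, in which C3 is sp2 and C4=C15 is part of an enone. Dimethyldioxirane in acetone at −20 °C then gives 36 directly. If the substrate bias is still wrong, a chiral ketone-derived dioxirane (Shi epoxidation) of the matching enantiomer replaces it.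

**Step 10.** The α-bromo ether 13 may ionise with loss of the 4-methoxybenzyl group, and the elimination may not be fully Z-selective. Fallback (alkyne route to the same lithium reagent), setting out from 11:
- KH and trichloroethylene in THF give the dichlorovinyl ether F13.
- n-BuLi at −78 °C and then MeOH give the ethynyl ether F14, kept cold because benzyl alkynyl ethers rearrange on warming.
- Et3B-initiated addition of Bu3SnH at −78 → 0 °C gives the (Z)-stannane F15 by anti addition.
- Tin–lithium exchange with n-BuLi comes back to the route at 15.

## Further compounds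

F1 | step 12 | trans-1-vinyl-2-isopropenylcyclohexanol with C3 silyl ether, C4 methylene, C5 acetal | O[C@]1(C=C)[C@H](C(C)=C)C[C@H](O[Si](C)(C)C(C)(C)C)C(=C)[C@@H]1OCOC
F2 | step 12 | ten-membered C6 trimethylsilyl enol ether without C8 oxygen | C[Si](C)(C)O/C1=C\CC/C(C)=C/C[C@H](O[Si](C)(C)C(C)(C)C)C(=C)[C@@H]1OCOC
F3 | step 12 | (7E)-cyclodecadienone (C6 ketone, C7=C8) | O=C1/C=C/C/C(C)=C/C[C@H](O[Si](C)(C)C(C)(C)C)C(=C)[C@@H]1OCOC
F4 | step 12 | C8 pinacolboryl ketone | O=C1C[C@H](B2OC(C)(C)C(C)(C)O2)C/C(C)=C/C[C@H](O[Si](C)(C)C(C)(C)C)C(=C)[C@@H]1OCOC
F5 | step 12 | C8 hydroxy ketone (8R) | O=C1C[C@H](O)C/C(C)=C/C[C@H](O[Si](C)(C)C(C)(C)C)C(=C)[C@@H]1OCOC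
F6 | step 12 | C8 4-methoxybenzyl ether of F5 | O=C1C[C@H](OCc2ccc(OC)cc2)C/C(C)=C/C[C@H](O[Si](C)(C)C(C)(C)C)C(=C)[C@@H]1OCOC
F7 | step 13 | C7 epimer of 21 (side chain cis to O8) | O=C1[C@H](CC(=O)OCC)[C@H](OCc2ccc(OC)cc2)C/C(C)=C/C[C@H](O[Si](C)(C)C(C)(C)C)C(=C)[C@@H]1OCOC
F8 | step 13 | cis-fused keto lactone (C7 epimer of 23) | C1C(=O)O[C@@H]2C/C(C)=C/C[C@H](O[Si](C)(C)C(C)(C)C)C(=C)[C@H](OCOC)C(=O)[C@H]12
F9 | step 15 | C6 epimer of 24 | C1C(=O)O[C@@H]2C/C(C)=C/C[C@H](O[Si](C)(C)C(C)(C)C)C(=C)[C@H](OCOC)[C@@H](O)[C@@H]12
F10 | step 15 | C6 chloroacetate with the configuration of 24 | C1C(=O)O[C@@H]2C/C(C)=C/C[C@H](O[Si](C)(C)C(C)(C)C)C(=C)[C@H](OCOC)[C@H](OC(=O)CCl)[C@@H]12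
F11 | step 20 | 3,6-diol with E C1=C10 alkene and C5 angelate | C=C1C(=O)O[C@@H]2C/C(C)=C/C[C@H](O)C(=C)[C@H](OC(=O)/C(C)=C\C)[C@H](O)[C@@H]12
F12 | step 20 | C3 ketone with E C1=C10 alkene (1,10-deoxy target) | C=C1C(=O)O[C@@H]2C/C(C)=C/CC(=O)C(=C)[C@H](OC(=O)/C(C)=C\C)[C@H](O)[C@@H]12
F13 | step 10 | (E)-1,2-dichlorovinyl 4-methoxybenzyl ether | Cl/C=C(/Cl)OCc1ccc(OC)cc1
F14 | step 10 | ethynyl 4-methoxybenzyl ether | C#COCc1ccc(OC)cc1
F15 | step 10 | (Z)-tributyl[2-(4-methoxybenzyloxy)vinyl]stannane | CCCC[Sn](CCCC)(CCCC)/C=C\OCc1ccc(OC)cc1
A1 | alternative 1 | ten-membered ring bridged by a 4-methylene-isoxazoline across C3 and C5 | CN(C)C[C@@H]1C(=O)O[C@@H]2C/C(C)=C/CC3=NO[C@@H](C3=C)[C@H](O[Si](CC)(CC)CC)[C@@H]12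
A2 | alternative 1 | open-chain lactone with C3 nitro group and C4=C5 terminal allene | CN(C)C[C@@H]1C(=O)O[C@H](C/C(C)=C/CC[N+](=O)[O-])[C@H]1[C@@H](O[Si](CC)(CC)CC)C=C=C
A3 | alternative 2 | trans-fused α-methylene lactone with C3 silyl ether, C5 angelate, C6 triethylsilyl ether | C=C1C(=O)O[C@@H]2C/C(C)=C/C[C@@H](O[Si](C)(C)C(C)(C)C)C(=C)[C@H](OC(=O)/C(C)=C\C)[C@H](O[Si](CC)(CC)CC)[C@@H]12
A4 | alternative 2 | ten-membered C7 ethynyl C8 carbinol | C#C[C@H]1[C@H](O)C/C(C)=C/C[C@@H](O[Si](C)(C)C(C)(C)C)C(=C)[C@H](OC(=O)/C(C)=C\C)[C@@H]1O[Si](CC)(CC)CC
A5 | alternative 3 | ten-membered (5Z)-4(15),5-diene with epoxide and α-methylene lactone | C=C1C(=O)O[C@@H]2C[C@@]3(C)O[C@@H]3C[C@@H](O[Si](C)(C)C(C)(C)C)C(=C)/C=C\[C@@H]12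
A6 | alternative 3 | lactone with C6 vinyl group and open chain ending in the 2-substituted butadiene | C=C1C(=O)O[C@H](C[C@@]2(C)O[C@@H]2C[C@@H](O[Si](C)(C)C(C)(C)C)C(=C)C=C)[C@H]1C=C
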